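The cyclopentenone ring (C1 ketone, C2=C3, C4–OAc, C5–OH; side-chain carbinol C1′) is traced back to a 3-substituted 4-pyranone. C3–C4 is then the only skeletal bond to be made, and the pyranone ring oxygen becomes O4. The key step exploits the trans O4/O5 pair on the two sp3 ring carbons next to the C1 enone, together with the C5/C1′ 1,2-diol, which carries a silanol tether. One irradiation contracts the heterocycle, forms C5–O, closes the carbocycle and a spiro dioxasilolane, sets C4 and C5, and leaves only C4–OH free for acetylation. The precursor is 3-[(1S)-1-hydroxytridecyl]-4-pyranone as its di-tert-butyl(hydroxy)silyl ether.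

Key step: step 6

Remark: the target is (4R,5S,1′S) with O4 and O5 trans; in 13 and 14 the C5 descriptor reads R only because the O–Si branch lifts C1′ above C4 in the priority order, and the spatial arrangement is unchanged.

Step 1
Reactants: 1 4H-pyran-4-one
Product: 2 3-iodo-4H-pyran-4-one
Conditions: NIS (1.0 equiv), CF3CO2H (0.3 equiv), MeCN, 50 °C, dark
Reagents that add atoms: N-iodosuccinimide, O=C1CCC(=O)N1I
Why: Electrophilic α-iodination of a β-alkoxy enone, the reaction type by which chromones and alkylated 4-pyranones are 3-halogenated: C3 is the nucleophilic enol-ether β-carbon, acid-activated NIS delivers iodine there, and one equivalent together with the deactivating first iodine should hold back 3,5-diiodination.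

Step 2
Reactants: 2 3-iodo-4H-pyran-4-one; 3 tridecanal
Product: 5 (±)-3-(1-hydroxytridecyl)-4H-pyran-4-one, via pyranonylmagnesium chloride 4 (not isolated)
Conditions: iPrMgCl·LiCl (1.05 equiv), THF, −40 °C; then 3 (1.2 equiv), −40 → 0 °C; then 1 M HCl
Reagents that add atoms: none
Why: Iodine–magnesium exchange with the LiCl-activated isopropyl Grignard reagent is fast at low temperature on α-iodo-β-alkoxy enones because the sp2 carbanion is stabilised inductively and by chelation to the neighbouring C=O, and 4 should add 1,2 to the aldehyde before it can ring-open; the carbinol centre forms racemic and is corrected in steps 3 and 4.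

Step 3
Reactants: 5 (±)-3-(1-hydroxytridecyl)-4H-pyran-4-one
Product: 6 3-tridecanoyl-4H-pyran-4-one
Conditions: Dess–Martin periodinane (1.2 equiv), CH2Cl2, 0 °C → rt
Reagents that add atoms: none
Why: Dess–Martin oxidation runs under neutral to weakly acidic conditions, so the allylic-type secondary carbinol should go to the ketone without exposing the electrophilic C2 of the 3-acylpyranone to base or nucleophiles.

Step 4
Reactants: 6 3-tridecanoyl-4H-pyran-4-one
Product: 7 3-[(1S)-1-hydroxytridecyl]-4H-pyran-4-one
Conditions: (R)-2-methyl-CBS-oxazaborolidine (20 mol %), catecholborane (1.5 equiv), toluene, −78 °C; then pH 7 buffer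
Reagents that add atoms: none
Why: Corey–Bakshi–Shibata reduction, in which the exocyclic ketone should bind the catalyst boron with the branched sp2 pyranonyl group as the large and the n-alkyl chain as the small substituent, so that the (R)-catalyst gives the (S)-carbinol as it does with aryl and α-substituted alkenyl n-alkyl ketones, while the vinylogous-ester ring carbonyl is too electron-rich to be reduced at −78 °C.

Step 5
Reactants: 7 3-[(1S)-1-hydroxytridecyl]-4H-pyran-4-one; 8 di-tert-butylsilyl bis(trifluoromethanesulfonate)
Product: 10 3-[(1S)-1-{[di-tert-butyl(hydroxy)silyl]oxy}tridecyl]-4H-pyran-4-one, via silyl triflate 9 (not isolated)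
Conditions: 8 (1.3 equiv), 2,6-lutidine (3 equiv), CH2Cl2, 0 °C; then H2O, rt
Reagents that add atoms: water, O
Why: O-silylation followed by hydrolysis, the known preparation of alkoxy-di-tert-butylsilanols: the two tert-butyl groups stop the reaction at mono-alkoxysilyl triflate 9, water displaces the second triflate to give a silanol too hindered to condense to a disiloxane, any reversible silylation of the ring carbonyl is undone in the same hydrolysis, and C1′ is not touched.

Step 6
Reactants: 10 3-[(1S)-1-{[di-tert-butyl(hydroxy)silyl]oxy}tridecyl]-4H-pyran-4-one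
Product: 13 (4S,5R,9R)-2,2-di-tert-butyl-4-dodecyl-9-hydroxy-1,3-dioxa-2-silaspiro[4.4]non-7-en-6-one (C5/C1′-O-silylene of the deacetyl target), via oxyallyl zwitterion 11 (not isolated), via spiro epoxy enol 12 (not isolated)
Conditions: hν (254 nm, low-pressure Hg lamps, quartz), (CF3)2CHOH, 2 mM, Ar, 15 °C, stopped near full conversion
Reagents that add atoms: none
Why: Proposed new method: on absorbing 254 nm light the dienone chromophore of 10 should join its two oxygen-bearing carbons (pyranone C2 and C6, target C4 and C3) in a disrotatory 4π electrocyclisation to give 11, an oxyallyl cation fused to an oxirane; the tethered Si–OH should then add to the terminus that carries the side chain (target C5) to give 12 after a proton shift, and the enol of 12 should expel the oxirane oxygen from target C3, which releases the C2=C3 enone and the C4 hydroxyl. The nearest precedent in type is the light-induced contraction of alkylated 4-pyranones and of their O-protonated forms to 4-hydroxycyclopent-2-enones, where an alcohol solvent, water or a side-chain hydroxyl quenches the zwitterion, and alkoxy-di-tert-butylsilanols are known tethered oxygen nucleophiles toward activated alkenes and epoxides; new here are the silanol as trap for this zwitterion and the spiro closure at the carbon that bears the tether. The carbocycle closes by the 4π electrocyclisation (a net contraction of the six-membered heterocycle once its C–O bond breaks) and the dioxasilolane closes by 5-exo-trig attack of oxygen on the oxyallyl terminus. C4 keeps the former ring oxygen and C5 takes its oxygen on the face away from the oxirane, so trans O4/O5 follows from the mechanism, whereas C5 relative to C1′ rests on allylic 1,3-strain in 11: with C1′–H eclipsing the oxyallyl C–O bond the silanoxy arm lies over one face and the dodecyl chain under the other, only the zwitterion whose oxirane sits on the chain side can be captured, and this places the chain cis to C4 on the dioxasilolane, as the target requires. Regioselectivity between the two oxyallyl termini is secured by the short O–Si–O tether, which reaches C5 only, while solvent capture at the unsubstituted terminus is held back by the very weakly nucleophilic (CF3)2CHOH and photodimerisation by high dilution. The facial argument is a prediction that must be tested, so the isomer with the opposite C4/C5 pair may also form and would be removed by chromatography here, with the relative configuration read from NOE contacts in the rigid spirocycle.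

Step 7
Reactants: 13 (4S,5R,9R)-2,2-di-tert-butyl-4-dodecyl-9-hydroxy-1,3-dioxa-2-silaspiro[4.4]non-7-en-6-one
Product: 14 (4S,5R,9R)-2,2-di-tert-butyl-4-dodecyl-6-oxo-1,3-dioxa-2-silaspiro[4.4]non-7-en-9-yl acetate
Conditions: Ac2O (1.5 equiv), pyridine (3 equiv), DMAP (5 mol %), CH2Cl2, 0 °C
Reagents that add atoms: acetic anhydride, CC(=O)OC(C)=O
Why: DMAP-catalysed acylation, in which the C4 hydroxyl is the only free OH, C5 carries no hydrogen so that E1cB loss of the new acetate is impossible, and the mild base at 0 °C should neither move the silylene nor touch C4.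

Step 8
Reactants: 14 (4S,5R,9R)-2,2-di-tert-butyl-4-dodecyl-6-oxo-1,3-dioxa-2-silaspiro[4.4]non-7-en-9-yl acetate
Product: 15 (1R,5S)-5-hydroxy-5-[(1S)-1-hydroxytridecyl]-4-oxocyclopent-2-en-1-yl acetate
Conditions: HF·pyridine, pyridine, THF, 0 °C (PTFE vessel)
Reagents that add atoms: none
Why: Fluoride cleavage of a silylene acetal, in which the strained five-membered di-tert-butylsilylene of a 1,2-diol is among the most labile silyl groups toward buffered HF and the weakly acidic medium should avoid acetate hydrolysis and O4-to-O1′ acyl migration, so that all three stereocentres are carried through unchanged.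

Compound list
1 | 4H-pyran-4-one | O=C1C=COC=C1 | starting material
2 | 3-iodo-4H-pyran-4-one | O=C1C=COC=C1I | intermediate
3 | tridecanal | CCCCCCCCCCCCC=O | starting material
4 | (4-oxo-4H-pyran-3-yl)magnesium chloride, LiCl complex, formed in situ | O=C1C=COC=C1[Mg]Cl | intermediate
5 | (±)-3-(1-hydroxytridecyl)-4H-pyran-4-one | CCCCCCCCCCCCC(O)C1=COC=CC1=O | intermediate
6 | 3-tridecanoyl-4H-pyran-4-one | CCCCCCCCCCCCC(=O)C1=COC=CC1=O | intermediate
7 | 3-[(1S)-1-hydroxytridecyl]-4H-pyran-4-one | CCCCCCCCCCCC[C@H](O)C1=COC=CC1=O | intermediate
8 | di-tert-butylsilyl bis(trifluoromethanesulfonate) | CC(C)(C)[Si](OS(=O)(=O)C(F)(F)F)(OS(=O)(=O)C(F)(F)F)C(C)(C)C | starting material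
9 | di-tert-butyl{[(1S)-1-(4-oxo-4H-pyran-3-yl)tridecyl]oxy}silyl trifluoromethanesulfonate, formed in situ | CCCCCCCCCCCC[C@H](O[Si](OS(=O)(=O)C(F)(F)F)(C(C)(C)C)C(C)(C)C)C1=COC=CC1=O | intermediate
10 | 3-[(1S)-1-{[di-tert-butyl(hydroxy)silyl]oxy}tridecyl]-4H-pyran-4-one | CCCCCCCCCCCC[C@H](O[Si](O)(C(C)(C)C)C(C)(C)C)C1=COC=CC1=O | intermediate
11 | 6-oxabicyclo[3.1.0]hexenyl oxyallyl zwitterion carrying the (1S)-silanoxytridecyl group on the cationic terminus, oxirane on the later O4 face, formed in situ | CCCCCCCCCCCC[C@H](O[Si](O)(C(C)(C)C)C(C)(C)C)[C+]1C([O-])=C[C@H]2O[C@@H]12 | intermediate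
12 | spiro dioxasilolane epoxy enol, O5 anti to the oxirane, formed in situ | CCCCCCCCCCCC[C@@H]1O[Si](C(C)(C)C)(C(C)(C)C)O[C@@]12C(O)=C[C@H]3O[C@@H]23 | intermediate
13 | (4S,5R,9R)-2,2-di-tert-butyl-4-dodecyl-9-hydroxy-1,3-dioxa-2-silaspiro[4.4]non-7-en-6-one | CCCCCCCCCCCC[C@@H]1O[Si](C(C)(C)C)(C(C)(C)C)O[C@@]12C(=O)C=C[C@H]2O | intermediate
14 | (4S,5R,9R)-2,2-di-tert-butyl-4-dodecyl-6-oxo-1,3-dioxa-2-silaspiro[4.4]non-7-en-9-yl acetate | CCCCCCCCCCCC[C@@H]1O[Si](C(C)(C)C)(C(C)(C)C)O[C@@]12C(=O)C=C[C@H]2OC(C)=O | intermediate
15 | (1R,5S)-5-hydroxy-5-[(1S)-1-hydroxytridecyl]-4-oxocyclopent-2-en-1-yl acetate | CCCCCCCCCCCC[C@H](O)[C@@]1(O)C(=O)C=C[C@H]1OC(C)=O | target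

Total step count: 8. Longest linear sequence: 8 steps (1 to 15).

Steps most likely to fail

Step 6 (labelled step). Three processes are at risk. The hindered silanol may add more slowly than the oxirane migrates, so that the zwitterion drains into the 2-pyranone manifold. The solvent may intercept the unsubstituted terminus. Both ring faces may be used alike, in which case the mismatched zwitterion has no productive exit through the tether.

The fallback uses known chemistry, sets out from 7 and comes back at 15. The tether is given up and 7 is irradiated at 254 nm as its 4-hydroxypyrylium ion in aqueous H2SO4 with CF3CH2OH as co-solvent. This is the established photohydration, in which water in large excess adds anti to the oxirane. After separation from regio- and stereoisomers it should give (4R,5S)-4,5-dihydroxy-5-[(1S)-1-hydroxytridecyl]cyclopent-2-en-1-one F1.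

2,2-Dimethoxypropane with pyridinium p-toluenesulfonate should then tie O5 and O1′ into (4S,5R,9R)-4-dodecyl-9-hydroxy-2,2-dimethyl-1,3-dioxaspiro[4.4]non-7-en-6-one F2, because the trans O4/O5 pair cannot be bridged and acetone ketals prefer the five-membered ring. Ac2O/pyridine gives (4S,5S,9R)-4-dodecyl-2,2-dimethyl-6-oxo-1,3-dioxaspiro[4.4]non-7-en-9-yl acetate F3, and CF3CO2H–H2O at 0 °C releases 15.

Step 4. The basic ring carbonyl may compete for boron and erode facial discrimination, or hydride may be delivered in a conjugate sense to the doubly activated C2.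

The fallback sets out from 5 and comes back at 7, and steps 3 and 4 are dropped. Racemic 5 undergoes acylative kinetic resolution with catalytic (R)-benzotetramisole, propanoic anhydride (0.6 equiv) and iPr2NEt in CHCl3 at 0 °C, a method that recognises a π-system next to the carbinol. By analogy with 1-arylalkanols the (R)-carbinol should be acylated faster, to (1R)-1-(4-oxo-4H-pyran-3-yl)tridecyl propanoate F4, and unreacted 7 is separated by chromatography. The sense of selection is checked on the racemate, and the other catalyst enantiomer is taken if needed.

Step 2. The magnesiated pyranone may ring-open by β-elimination of the ring oxygen, or the exchange reagent may add to C2/C6 of the ring.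

The fallback sets out from 2 and comes back at 6, and step 3 is dropped. Direct insertion of Zn dust activated by LiCl into the C–I bond in THF at 25 °C avoids any nucleophilic alkylmetal and gives the more covalent (4-oxo-4H-pyran-3-yl)zinc iodide F5. This is coupled in the same flask with tridecanoyl chloride under Pd(PPh3)4 catalysis (Negishi acylation) to give ketone 6.

Further compounds
F1 | step 6 | (4R,5S)-4,5-dihydroxy-5-[(1S)-1-hydroxytridecyl]cyclopent-2-en-1-one | CCCCCCCCCCCC[C@H](O)[C@@]1(O)C(=O)C=C[C@H]1O
F2 | step 6 | (4S,5R,9R)-4-dodecyl-9-hydroxy-2,2-dimethyl-1,3-dioxaspiro[4.4]non-7-en-6-one | CCCCCCCCCCCC[C@@H]1OC(C)(C)O[C@@]12C(=O)C=C[C@H]2O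
F3 | step 6 | (4S,5S,9R)-4-dodecyl-2,2-dimethyl-6-oxo-1,3-dioxaspiro[4.4]non-7-en-9-yl acetate | CCCCCCCCCCCC[C@@H]1OC(C)(C)O[C@@]12C(=O)C=C[C@H]2OC(C)=O
F4 | step 4 | (1R)-1-(4-oxo-4H-pyran-3-yl)tridecyl propanoate | CCCCCCCCCCCC[C@@H](OC(=O)CC)C1=COC=CC1=O
F5 | step 2 | (4-oxo-4H-pyran-3-yl)zinc iodide | O=C1C=COC=C1[Zn]I
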